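The seven-membered ring is cut into a four-carbon arc (C7–C10) and a three-carbon arc (C6–C5–C1, shared with the cyclopentane). A rhodium vinyl carbene, released from a 7-cyclopentenylcycloheptatriene, cyclopropanates a 2-triflyloxy-3-methylbutadiene and the divinylcyclopropane rearranges in the same flask: C6–C7, C1–C10 and the quaternary C1 arise in one operation. The step exploits that the resulting 1,4-cycloheptadiene carries its alkenes exactly where the target needs H5/O6 (C5=C6, hydroboration) and CH3-8/O9 (C8=C9 enol triflate, later enone and allylic alcohol). A C4 silyloxy stereocenter from a CBS reduction steers C1 and is then exchanged for the isopropyl carbinol.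

Key step: step 5

Remark on conventions and assumptions: locants follow the carbon skeleton of the target (C1 methyl-bearing ring-fusion carbon; C2, C3 cyclopentane CH2; C4 isopropyl carbinol carbon; C5 ring-fusion CH; C6 ester-bearing carbon; C7 alkene CH; C8 methyl-bearing alkene carbon; C9 allylic carbinol carbon; C10 CH2); β is the face of the C1 methyl. Compounds 1, 4, 7 and 22 are taken as commercial.

Step 1
Reactants: 1 2-bromo-3-methylcyclopent-2-en-1-one
Product: 2 (S)-2-bromo-3-methylcyclopent-2-en-1-ol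
Conditions: (R)-2-methyl-CBS-oxazaborolidine (10 mol %), BH3·SMe2, THF, −20 °C
Reagents that add atoms: none
Why: Corey–Bakshi–Shibata reduction; with the bromoalkenyl arm as the large substituent the (R)-oxazaborolidine should deliver hydride to the face that gives the (S)-carbinol (C4), the only source of absolute configuration in the route.

Step 2
Reactants: 2 (S)-2-bromo-3-methylcyclopent-2-en-1-ol
Product: 3 (S)-[(2-bromo-3-methylcyclopent-2-en-1-yl)oxy]triethylsilane
Conditions: Et3SiCl, imidazole, CH2Cl2, 0 °C to rt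
Reagents that add atoms: chlorotriethylsilane CC[Si](Cl)(CC)CC
Why: Standard silylation of a secondary allylic alcohol; the silyl ether masks the hydroxyl toward organolithium and carbene chemistry and supplies the steric bias used in steps 5 and 6.

Step 3
Reactants: 3 (S)-[(2-bromo-3-methylcyclopent-2-en-1-yl)oxy]triethylsilane, 4 tropylium tetrafluoroborate
Product: 6 7-[(5S)-2-methyl-5-(triethylsilyloxy)cyclopent-1-en-1-yl]cyclohepta-1,3,5-triene, via alkenyllithium 5 (not isolated)
Conditions: t-BuLi (2.1 equiv), Et2O, −78 °C; then 4, THF, −78 °C to rt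
Reagents that add atoms: none
Why: Bromine–lithium exchange gives an alkenyllithium that cannot β-eliminate within the ring, and its nucleophilic addition to the tropylium cation should give the 7-alkenylcycloheptatriene.

Step 4
Reactants: 7 3-methylbut-3-en-2-one
Product: 9 3-methylbuta-1,3-dien-2-yl trifluoromethanesulfonate, via potassium dienolate 8 (not isolated)
Conditions: KN(SiMe3)2, THF, −78 °C; PhNTf2, −78 to 0 °C
Reagents that add atoms: N-phenylbis(trifluoromethanesulfonimide) O=S(=O)(N(c1ccccc1)S(=O)(=O)C(F)(F)F)C(F)(F)F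
Why: Enolate O-sulfonylation; the ketone has a single enolisable position, so the 2-triflyloxydiene should form regiospecifically.

Step 5
Reactants: 6 7-[(5S)-2-methyl-5-(triethylsilyloxy)cyclopent-1-en-1-yl]cyclohepta-1,3,5-triene, 9 3-methylbuta-1,3-dien-2-yl trifluoromethanesulfonate
Product: 11 (3S,8aR)-6,8a-dimethyl-3-(triethylsilyloxy)-1,2,3,5,8,8a-hexahydroazulen-7-yl trifluoromethanesulfonate, via cis-divinylcyclopropane 10 (not isolated)
Conditions: Rh2(O2CCF3)4 (5 mol %), 9 (4 equiv), ClCH2CH2Cl, 60 °C; then PhMe, 130 °C (sealed tube)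
Reagents that add atoms: none
Why: Divalent rhodium opens the norcaradiene valence tautomer of 6 (retro-Buchner decarbenation, loss of benzene) to a catalyst-bound cyclopentenyl carbene at C6, which cyclopropanates the isopropenyl C7=C8 bond of 9 to give 10; on heating, 10 undergoes the [3,3] Cope rearrangement through a boat transition state (C6–C8 cleaved, C1–C10 formed), so C6–C7 and C1–C10 are made in one flask operation. The closest known reaction type is the formal (4+3) cycloaddition of non-acceptor vinyl carbenes with 1,3-dienes by tandem cyclopropanation and divinylcyclopropane rearrangement. The cyclopropane is closed by [2+1] carbene transfer and the seven-membered ring by the sigmatropic ring enlargement of that cyclopropane, not by a polar cyclisation. The new quaternary stereocenter C1 is controlled by the C4 silyloxy stereocenter: the alkene should approach the s-trans carbene anti to the OSiEt3 group, and in the boat transition state the cyclopropane carbon C8 lies over the cyclopentene face syn to C4–H, so C10 bonds to C1 on the α face. Regioselectivity (C6 to C7, not to C10) is secured by the triflyloxy group, which deactivates the C9=C10 alkene toward the electrophilic carbene while attack at C7 develops tertiary allylic cation character at C8. Any trans-divinylcyclopropane should equilibrate to the cis isomer at the Cope temperature through the bis-allylic diradical, and the inward-pointing C1 methyl should only raise the temperature needed.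

Step 6
Reactants: 11 (3S,8aR)-6,8a-dimethyl-3-(triethylsilyloxy)-1,2,3,5,8,8a-hexahydroazulen-7-yl trifluoromethanesulfonate
Product: 13 (3S,3aS,4S,8aR)-4-hydroxy-6,8a-dimethyl-3-(triethylsilyloxy)-1,2,3,3a,4,5,8,8a-octahydroazulen-7-yl trifluoromethanesulfonate, via alkylborane 12 (not isolated)
Conditions: BH3·THF, THF, 0 °C to rt; then NaOH, H2O2, 0 °C
Reagents that add atoms: hydrogen peroxide OO
Why: Hydroboration–oxidation; borane should add syn and anti-Markovnikov to the trisubstituted C5=C6 bond from the α face (anti to the C4 silyloxy group and the C1 methyl), setting H5 α (trans ring fusion) and, after oxidation with retention, O6 α, while the tetrasubstituted, electron-poor enol triflate is inert.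

Step 7
Reactants: 13 (3S,3aS,4S,8aR)-4-hydroxy-6,8a-dimethyl-3-(triethylsilyloxy)-1,2,3,3a,4,5,8,8a-octahydroazulen-7-yl trifluoromethanesulfonate
Product: 14 (3S,3aR,4S,8aR)-4-(tert-butyldimethylsilyloxy)-6,8a-dimethyl-3-(triethylsilyloxy)-1,2,3,3a,4,5,8,8a-octahydroazulen-7-yl trifluoromethanesulfonate
Conditions: t-BuMe2SiOTf, 2,6-lutidine, CH2Cl2, −78 to 0 °C
Reagents that add atoms: tert-butyldimethylsilyl trifluoromethanesulfonate CC(C)(C)[Si](C)(C)OS(=O)(=O)C(F)(F)F
Why: Silylation of the hindered secondary alcohol with a silyl triflate; the tert-butyldimethylsilyl ether is chosen to survive the acidic removal of the triethylsilyl group.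

Step 8
Reactants: 14 (3S,3aR,4S,8aR)-4-(tert-butyldimethylsilyloxy)-6,8a-dimethyl-3-(triethylsilyloxy)-1,2,3,3a,4,5,8,8a-octahydroazulen-7-yl trifluoromethanesulfonate
Product: 15 (3S,3aR,4S,8aR)-4-(tert-butyldimethylsilyloxy)-3-hydroxy-6,8a-dimethyl-1,2,3,3a,4,5,8,8a-octahydroazulen-7-yl trifluoromethanesulfonate
Conditions: PPTS (cat.), MeOH/CH2Cl2, 0 °C
Reagents that add atoms: none
Why: Acid-catalysed methanolysis (selective desilylation) should cleave the secondary triethylsilyl ether much faster than the tert-butyldimethylsilyl ether.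

Step 9
Reactants: 15 (3S,3aR,4S,8aR)-4-(tert-butyldimethylsilyloxy)-3-hydroxy-6,8a-dimethyl-1,2,3,3a,4,5,8,8a-octahydroazulen-7-yl trifluoromethanesulfonate
Product: 16 (3aS,4S,8aR)-4-(tert-butyldimethylsilyloxy)-6,8a-dimethyl-3-oxo-1,2,3,3a,4,5,8,8a-octahydroazulen-7-yl trifluoromethanesulfonate
Conditions: Dess–Martin periodinane, CH2Cl2, 0 °C to rt
Reagents that add atoms: none
Why: Dess–Martin oxidation of the secondary alcohol under near-neutral conditions, which should leave the epimerisable C5 center and the β-silyloxy group untouched.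

Step 10
Reactants: 16 (3aS,4S,8aR)-4-(tert-butyldimethylsilyloxy)-6,8a-dimethyl-3-oxo-1,2,3,3a,4,5,8,8a-octahydroazulen-7-yl trifluoromethanesulfonate
Product: 17 (3R,3aS,4S,8aR)-4-(tert-butyldimethylsilyloxy)-3-hydroxy-6,8a-dimethyl-3-(propan-2-yl)-1,2,3,3a,4,5,8,8a-octahydroazulen-7-yl trifluoromethanesulfonate
Conditions: i-PrLi, CeCl3, THF, −78 °C
Reagents that add atoms: isopropyllithium [Li]C(C)C
Why: 1,2-Addition of a weakly basic organocerium reagent to the enolisable cyclopentanone; attack anti to the adjacent C5–C6 bond and the C1 methyl (α face) should give the 4β tertiary alcohol.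

Step 11
Reactants: 17 (3R,3aS,4S,8aR)-4-(tert-butyldimethylsilyloxy)-3-hydroxy-6,8a-dimethyl-3-(propan-2-yl)-1,2,3,3a,4,5,8,8a-octahydroazulen-7-yl trifluoromethanesulfonate
Product: 20 (3R,3aS,4S,8aR)-4-(tert-butyldimethylsilyloxy)-6,8a-dimethyl-3-(propan-2-yl)-3-(trimethylsilyloxy)-2,3,3a,4,8,8a-hexahydroazulen-7(1H)-one, via dilithium enolate 18 (not isolated), via silyl enol ether 19 (not isolated)
Conditions: MeLi (3.5 equiv), THF, −78 to 0 °C; Me3SiCl, Et3N, −78 °C to rt; then Pd(OAc)2 (1.1 equiv), MeCN, rt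
Reagents that add atoms: chlorotrimethylsilane C[Si](C)(C)Cl
Why: Methyllithium should deprotonate the hydroxyl and attack the sulfonyl sulfur of the enol triflate, releasing the C8=C9 lithium enolate regiospecifically; silylation and Saegusa–Ito oxidation (palladation at C8, β-hydride loss from C7) should give the C7=C8 enone.

Step 12
Reactants: 20 (3R,3aS,4S,8aR)-4-(tert-butyldimethylsilyloxy)-6,8a-dimethyl-3-(propan-2-yl)-3-(trimethylsilyloxy)-2,3,3a,4,8,8a-hexahydroazulen-7(1H)-one
Product: 21 (3R,3aS,4S,8aR)-3,4-dihydroxy-6,8a-dimethyl-3-(propan-2-yl)-2,3,3a,4,8,8a-hexahydroazulen-7(1H)-one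
Conditions: HF·pyridine, pyridine, THF, 0 °C to rt
Reagents that add atoms: none
Why: Fluoride-mediated cleavage of both silyl ethers under mildly acidic conditions that avoid base-induced isomerisation of the γ-hydroxy enone.

Step 13
Reactants: 21 (3R,3aS,4S,8aR)-3,4-dihydroxy-6,8a-dimethyl-3-(propan-2-yl)-2,3,3a,4,8,8a-hexahydroazulen-7(1H)-one, 22 4-methoxybenzoyl chloride
Product: 23 (3R,3aS,4S,8aR)-3-hydroxy-6,8a-dimethyl-7-oxo-3-(propan-2-yl)-1,2,3,3a,4,7,8,8a-octahydroazulen-4-yl 4-methoxybenzoate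
Conditions: DMAP, pyridine, CH2Cl2, 0 °C to rt
Reagents that add atoms: none
Why: Nucleophile-catalysed acylation should take the secondary allylic C6 hydroxyl and leave the tertiary C4 hydroxyl free.

Step 14
Reactants: 23 (3R,3aS,4S,8aR)-3-hydroxy-6,8a-dimethyl-7-oxo-3-(propan-2-yl)-1,2,3,3a,4,7,8,8a-octahydroazulen-4-yl 4-methoxybenzoate
Product: 24 (3R,3aS,4S,7R,8aR)-3,7-dihydroxy-6,8a-dimethyl-3-(propan-2-yl)-1,2,3,3a,4,7,8,8a-octahydroazulen-4-yl 4-methoxybenzoate
Conditions: NaBH4, CeCl3·7H2O, MeOH, −78 °C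
Reagents that add atoms: none
Why: Luche reduction; 1,2-hydride delivery to the enone from the α face, opposite the pseudoaxial C1 methyl, should set the 9β allylic alcohol without touching the aryl ester.

Compound list
1 | 2-bromo-3-methylcyclopent-2-en-1-one | CC1=C(Br)C(=O)CC1 | starting material
2 | (S)-2-bromo-3-methylcyclopent-2-en-1-ol | CC1=C(Br)[C@@H](O)CC1 | intermediate
3 | (S)-[(2-bromo-3-methylcyclopent-2-en-1-yl)oxy]triethylsilane | CC1=C(Br)[C@@H](O[Si](CC)(CC)CC)CC1 | intermediate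
4 | tropylium tetrafluoroborate | C1=CC=C[CH+]C=C1.F[B-](F)(F)F | starting material
5 | [(5S)-2-methyl-5-(triethylsilyloxy)cyclopent-1-en-1-yl]lithium | CC1=C([Li])[C@@H](O[Si](CC)(CC)CC)CC1 | intermediate
6 | 7-[(5S)-2-methyl-5-(triethylsilyloxy)cyclopent-1-en-1-yl]cyclohepta-1,3,5-triene | CC1=C(C2C=CC=CC=C2)[C@@H](O[Si](CC)(CC)CC)CC1 | intermediate
7 | 3-methylbut-3-en-2-one | CC(=O)C(C)=C | starting material
8 | potassium 3-methylbuta-1,3-dien-2-olate | C=C(C)C(=C)[O-].[K+] | intermediate
9 | 3-methylbuta-1,3-dien-2-yl trifluoromethanesulfonate | C=C(C)C(=C)OS(=O)(=O)C(F)(F)F | intermediate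
10 | 1-[(1S,2S)-1-methyl-2-{(5S)-2-methyl-5-(triethylsilyloxy)cyclopent-1-en-1-yl}cyclopropyl]ethenyl trifluoromethanesulfonate (cyclopentenyl and triflyloxyvinyl cis) | CC1=C([C@@H]2C[C@]2(C)C(=C)OS(=O)(=O)C(F)(F)F)[C@@H](O[Si](CC)(CC)CC)CC1 | intermediate
11 | (3S,8aR)-6,8a-dimethyl-3-(triethylsilyloxy)-1,2,3,5,8,8a-hexahydroazulen-7-yl trifluoromethanesulfonate (C4 OSiEt3 β; C1 CH3 β; C5=C6; C8=C9) | C1=C2[C@@H](O[Si](CC)(CC)CC)CC[C@]2(C)CC(OS(=O)(=O)C(F)(F)F)=C(C)C1 | intermediate
12 | C6 alkylborane from 11 (BH2 α at C6; H α at C5) | B[C@H]2CC(C)=C(OS(=O)(=O)C(F)(F)F)C[C@@]3(C)CC[C@H](O[Si](CC)(CC)CC)[C@H]23 | intermediate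
13 | (3S,3aS,4S,8aR)-4-hydroxy-6,8a-dimethyl-3-(triethylsilyloxy)-1,2,3,3a,4,5,8,8a-octahydroazulen-7-yl trifluoromethanesulfonate (H5 α; OH6 α) | O[C@H]2CC(C)=C(OS(=O)(=O)C(F)(F)F)C[C@@]3(C)CC[C@H](O[Si](CC)(CC)CC)[C@H]23 | intermediate
14 | (3S,3aR,4S,8aR)-4-(tert-butyldimethylsilyloxy)-6,8a-dimethyl-3-(triethylsilyloxy)-1,2,3,3a,4,5,8,8a-octahydroazulen-7-yl trifluoromethanesulfonate | CC(C)(C)[Si](C)(C)O[C@H]2CC(C)=C(OS(=O)(=O)C(F)(F)F)C[C@@]3(C)CC[C@H](O[Si](CC)(CC)CC)[C@H]23 | intermediate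
15 | (3S,3aR,4S,8aR)-4-(tert-butyldimethylsilyloxy)-3-hydroxy-6,8a-dimethyl-1,2,3,3a,4,5,8,8a-octahydroazulen-7-yl trifluoromethanesulfonate | CC(C)(C)[Si](C)(C)O[C@H]2CC(C)=C(OS(=O)(=O)C(F)(F)F)C[C@@]3(C)CC[C@H](O)[C@H]23 | intermediate
16 | (3aS,4S,8aR)-4-(tert-butyldimethylsilyloxy)-6,8a-dimethyl-3-oxo-1,2,3,3a,4,5,8,8a-octahydroazulen-7-yl trifluoromethanesulfonate | CC(C)(C)[Si](C)(C)O[C@H]2CC(C)=C(OS(=O)(=O)C(F)(F)F)C[C@@]3(C)CCC(=O)[C@H]23 | intermediate
17 | (3R,3aS,4S,8aR)-4-(tert-butyldimethylsilyloxy)-3-hydroxy-6,8a-dimethyl-3-(propan-2-yl)-1,2,3,3a,4,5,8,8a-octahydroazulen-7-yl trifluoromethanesulfonate | CC(C)(C)[Si](C)(C)O[C@H]2CC(C)=C(OS(=O)(=O)C(F)(F)F)C[C@@]3(C)CC[C@@](O)(C(C)C)[C@H]23 | intermediate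
18 | dilithium C9 enolate and C4 alkoxide from 17 | CC(C)(C)[Si](C)(C)O[C@H]2CC(C)=C(O[Li])C[C@@]3(C)CC[C@@](O[Li])(C(C)C)[C@H]23 | intermediate
19 | (3R,3aS,4S,8aR)-4-(tert-butyldimethylsilyloxy)-6,8a-dimethyl-3-(propan-2-yl)-3,7-bis(trimethylsilyloxy)-1,2,3,3a,4,5,8,8a-octahydroazulene | CC(C)(C)[Si](C)(C)O[C@H]2CC(C)=C(O[Si](C)(C)C)C[C@@]3(C)CC[C@@](O[Si](C)(C)C)(C(C)C)[C@H]23 | intermediate
20 | (3R,3aS,4S,8aR)-4-(tert-butyldimethylsilyloxy)-6,8a-dimethyl-3-(propan-2-yl)-3-(trimethylsilyloxy)-2,3,3a,4,8,8a-hexahydroazulen-7(1H)-one | CC(C)(C)[Si](C)(C)O[C@H]2C=C(C)C(=O)C[C@@]3(C)CC[C@@](O[Si](C)(C)C)(C(C)C)[C@H]23 | intermediate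
21 | (3R,3aS,4S,8aR)-3,4-dihydroxy-6,8a-dimethyl-3-(propan-2-yl)-2,3,3a,4,8,8a-hexahydroazulen-7(1H)-one | O[C@H]2C=C(C)C(=O)C[C@@]3(C)CC[C@@](O)(C(C)C)[C@H]23 | intermediate
22 | 4-methoxybenzoyl chloride | COc1ccc(cc1)C(=O)Cl | starting material
23 | (3R,3aS,4S,8aR)-3-hydroxy-6,8a-dimethyl-7-oxo-3-(propan-2-yl)-1,2,3,3a,4,7,8,8a-octahydroazulen-4-yl 4-methoxybenzoate | COc1ccc(C(=O)O[C@H]2C=C(C)C(=O)C[C@@]3(C)CC[C@@](O)(C(C)C)[C@H]23)cc1 | intermediate
24 | (3R,3aS,4S,7R,8aR)-3,7-dihydroxy-6,8a-dimethyl-3-(propan-2-yl)-1,2,3,3a,4,7,8,8a-octahydroazulen-4-yl 4-methoxybenzoate | COc1ccc(C(=O)O[C@H]2C=C(C)[C@H](O)C[C@@]3(C)CC[C@@](O)(C(C)C)[C@H]23)cc1 | target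

Total step count: 14. Longest linear sequence: 13 steps (steps 1–3 and 5–14); step 4 is a one-step branch.

Steps most likely to fail

Step 5. Carbene release from the hindered, tetrasubstituted alkenylcycloheptatriene may be slower than thermal hydrogen shifts of the triene, so that little cyclopropanation takes place. As a fallback, setting out from 3, the alkenyllithium 5 would be quenched with N,N-dimethylformamide to give (5S)-2-methyl-5-(triethylsilyloxy)cyclopent-1-ene-1-carbaldehyde F1, which would be condensed with 4-methylbenzenesulfonohydrazide to the N-tosylhydrazone F2. Its sodium salt (NaH) would be warmed with 9 and Rh2(OAc)4, so that the vinyldiazomethane F3 formed by Bamford–Stevens fragmentation is trapped at once as the same carbene. Cyclopropanation and rearrangement would then rejoin the route at 11.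

Step 11. Attack of methyllithium at the sulfonyl sulfur may be incomplete, and β-hydride loss from the palladium enolate may run toward the C8 methyl group and give the exocyclic methylene ketone. As a fallback, setting out from 17, Miyaura borylation (PdCl2(dppf), B2pin2, KOAc) would give the alkenyl pinacol boronate F4, and oxidation (NaBO3) the saturated C9 ketone F5. Bromination at the more substituted α-carbon (phenyltrimethylammonium tribromide) would give the C8 bromo ketone F6, and dehydrobromination (Li2CO3, LiBr, DMF, 120 °C) the C7=C8 enone F7. HF·pyridine would then lead back to the route at 21.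

Step 14. Hydride may be delivered to the β face of the C9 carbonyl and give the 9α-alcohol. As a fallback, setting out from 23, the 9α-alcohol F8 obtained in that case would be inverted by a Mitsunobu reaction (4-nitrobenzoic acid, PPh3, diisopropyl azodicarboxylate) to the 9β 4-nitrobenzoate F9. The more electrophilic nitrobenzoate would then be removed selectively (K2CO3, MeOH, 0 °C) to reach 24.

Further compounds
F1 | step 5 | (5S)-2-methyl-5-(triethylsilyloxy)cyclopent-1-ene-1-carbaldehyde | CC1=C(C=O)[C@@H](O[Si](CC)(CC)CC)CC1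
F2 | step 5 | N-tosylhydrazone of F1 (E) | CC1=C(/C=N/NS(=O)(=O)c2ccc(C)cc2)[C@@H](O[Si](CC)(CC)CC)CC1
F3 | step 5 | [(5S)-1-(diazomethyl)-2-methylcyclopent-1-en-5-yl]oxytriethylsilane (not isolated) | CC1=C(C=[N+]=[N-])[C@@H](O[Si](CC)(CC)CC)CC1
F4 | step 11 | C9 alkenyl pinacol boronate from 17 | CC(C)(C)[Si](C)(C)O[C@H]2CC(C)=C(B4OC(C)(C)C(C)(C)O4)C[C@@]3(C)CC[C@@](O)(C(C)C)[C@H]23
F5 | step 11 | saturated C9 ketone (C8 epimers) | CC(C)(C)[Si](C)(C)O[C@H]2CC(C)C(=O)C[C@@]3(C)CC[C@@](O)(C(C)C)[C@H]23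
F6 | step 11 | C8 bromo C9 ketone | CC(C)(C)[Si](C)(C)O[C@H]2CC(C)(Br)C(=O)C[C@@]3(C)CC[C@@](O)(C(C)C)[C@H]23
F7 | step 11 | C7=C8 enone with C6 tert-butyldimethylsilyl ether and free C4 hydroxyl | CC(C)(C)[Si](C)(C)O[C@H]2C=C(C)C(=O)C[C@@]3(C)CC[C@@](O)(C(C)C)[C@H]23
F8 | step 14 | 9α-alcohol (C9 epimer of 24) | COc1ccc(C(=O)O[C@H]2C=C(C)[C@@H](O)C[C@@]3(C)CC[C@@](O)(C(C)C)[C@H]23)cc1
F9 | step 14 | 9β 4-nitrobenzoate of 24 | COc1ccc(C(=O)O[C@H]2C=C(C)[C@H](OC(=O)c4ccc(cc4)[N+](=O)[O-])C[C@@]3(C)CC[C@@](O)(C(C)C)[C@H]23)cc1
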